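**Plan**

1. Retrosynthesis: cut the acetate, then the lactone C–O bond. Next cut the bond between the side-chain CH(CH2OAc) carbon and the lactone β-carbon, together with the exocyclic methylene (dianionic Ireland–Claisen of an (R)-malate allyl ester). Then cut both C1–C2 and C3–C3a of the cyclopentane (radical [3+2] annulation, phenyl vinyl sulfone as ethylene equivalent), and last the allyl–C7a bond.
2. Forward: cyclohexanone → quaternary C7a → (E)-alkenyl arm on C7a and xanthate on the neighbouring carbinol → cyclopentane closed onto the cyclohexane → side chain grown from the acetaldehyde arm → γ-lactone closed → acetate.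
3. Enabling feature: the C2–C3 ethano bridge of the five-membered ring joins the ring-fusion CH (C3a) and the side-chain CH (C1), and both are bonded to quaternary C7a. A C3a radical carrying a C7a-alkenyl group is therefore a homoallyl radical that can take up a two-carbon alkene and close 5-exo.
4. Stereochemistry: C7a by PHOX–palladium catalysis; C3a and C1 relayed from C7a in the key step; the three side-chain centres from (R)-malic acid through the chelated enolate and chair transition state of the Claisen step.

Key step: step 8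

Assumption: (R)-t-BuPHOX is taken to give the R ketone 5 (mirror image of the sense expected for the S ligand); the carbinol epimers of 11–13 and the sulfone epimers of 15 are carried as mixtures because both centres are erased later.

Abbreviation: Hy = trans-fused 4,4,7a-trimethyloctahydro-1H-inden-1-yl group of the target (ring-fusion H and 7a-methyl trans, C1 substituent cis to the 7a-methyl; (1R,3aS,7aS) in the target; the CIP letters of the ring change with the C1 substituent, the SMILES are authoritative).

**Step 1**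
Reactants: 1 2,2,6-trimethylcyclohexan-1-one; 2 allyl chloroformate
Product: 4 allyl 2,6,6-trimethylcyclohex-1-en-1-yl carbonate, via lithium enolate 3 (not isolated)
Conditions: LiN(SiMe3)2, THF, 0 °C; then 2, −78 to 25 °C
Reagents that add atoms: none
Why: The ketone has one enolisable position, so its lithium enolate is a single regioisomer and O-acylation by the chloroformate (enolate O-acylation) gives the enol carbonate needed for the Tsuji allylation.

**Step 2**
Reactants: 4 allyl 2,6,6-trimethylcyclohex-1-en-1-yl carbonate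
Product: 5 (2R)-2-allyl-2,6,6-trimethylcyclohexan-1-one
Conditions: Pd2(dba)3 (2.5 mol %), (R)-t-BuPHOX (6 mol %), THF, 25 °C
Reagents that add atoms: none
Why: Decarboxylative asymmetric Tsuji allylation: zerovalent palladium ionises the allyl carbonate, CO2 is lost and the enolate recombines with the π-allyl unit inside the chiral PHOX pocket, which sets the quaternary stereocentre (future C7a); this ketone class has close precedent.

**Step 3**
Reactants: 5 (2R)-2-allyl-2,6,6-trimethylcyclohexan-1-one
Product: 7 (2R)-2-(3-hydroxypropyl)-2,6,6-trimethylcyclohexan-1-one, via alkyl-9-BBN adduct 6 (not isolated)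
Conditions: 9-BBN, THF, 0 to 25 °C; then NaOH, H2O2, H2O, 0 °C
Reagents that add atoms: hydrogen peroxide, OO
Why: Anti-Markovnikov hydroboration–oxidation of the terminal alkene; the ketone, flanked by two quaternary carbons, should be inert to the bulky borane.

**Step 4**
Reactants: 7 (2R)-2-(3-hydroxypropyl)-2,6,6-trimethylcyclohexan-1-one
Product: 9 (2E)-3-[(1R)-1,3,3-trimethyl-2-oxocyclohexyl]prop-2-enal, via saturated aldehyde 8 (not isolated)
Conditions: IBX (3 equiv), DMSO, 25 °C then 75 °C
Reagents that add atoms: none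
Why: IBX oxidises the primary alcohol to aldehyde 8 and on heating dehydrogenates it to the conjugated enal (IBX α,β-dehydrogenation of carbonyl compounds); the γ-carbon is quaternary and the ketone has no α-hydrogen, so only the E-enal can form.

**Step 5**
Reactants: 9 (2E)-3-[(1R)-1,3,3-trimethyl-2-oxocyclohexyl]prop-2-enal
Product: 10 (2R)-2-[(1E)-3,3-dimethoxyprop-1-en-1-yl]-2,6,6-trimethylcyclohexan-1-one
Conditions: HC(OMe)3, MeOH, PPTS (cat.), 25 °C
Reagents that add atoms: trimethyl orthoformate, COC(OC)OC
Why: Acid-catalysed acetalisation turns the electron-poor enal into an unactivated alkene, as the polarity match of the radical step requires, and protects the aldehyde; the hindered ketone should not ketalise.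

**Step 6**
Reactants: 10 (2R)-2-[(1E)-3,3-dimethoxyprop-1-en-1-yl]-2,6,6-trimethylcyclohexan-1-one
Product: 11 (2R)-2-[(1E)-3,3-dimethoxyprop-1-en-1-yl]-2,6,6-trimethylcyclohexan-1-ol (both C1 epimers)
Conditions: LiAlH4, Et2O, 0 °C to reflux
Reagents that add atoms: none
Why: Hydride reduction of the hindered ketone; the carbinol configuration is irrelevant because this carbon becomes a planar radical.

**Step 7**
Reactants: 11 (2R)-2-[(1E)-3,3-dimethoxyprop-1-en-1-yl]-2,6,6-trimethylcyclohexan-1-ol
Product: 13 O-{(2R)-2-[(1E)-3,3-dimethoxyprop-1-en-1-yl]-2,6,6-trimethylcyclohexyl} S-methyl carbonodithioate, via sodium xanthate 12 (not isolated)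
Conditions: NaH, imidazole (cat.), THF, 60 °C; CS2, 25 °C; MeI, 25 °C
Reagents that add atoms: carbon disulfide, S=C=S; iodomethane, CI
Why: Xanthate formation (first stage of a Barton–McCombie deoxygenation) from the alkoxide, CS2 and MeI; the carbinol has no β-hydrogen, so Chugaev elimination cannot compete.

**Step 8**
Reactants: 13 the xanthate; 14 phenyl vinyl sulfone
Product: 15 1-(2,2-dimethoxyethyl)-4,4,7a-trimethyl-2-(phenylsulfonyl)octahydro-1H-indene (Hy–CH2CH(OMe)2 with PhSO2 at C2; both C2 epimers)
Conditions: (Me3Si)3SiH (syringe pump), AIBN, 14 (5 equiv), PhMe, 90 °C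
Reagents that add atoms: none
Why: A silyl radical adds to the thiocarbonyl of 13 and fragmentation gives the secondary cyclohexyl radical at the carbinol carbon (future C3a), a homoallyl radical that adds as a nucleophilic radical to the CH2 terminus of 14; the electrophilic α-sulfonyl radical then attacks the alkene carbon attached to the quaternary centre and the resulting secondary radical takes hydrogen from the silane, so C3–C3a and C1–C2 form in one chain reaction. The closest known reaction type is the radical [3+2] annulation of homoallyl radicals with electron-poor alkenes, a Giese addition followed by cyclisation. The cyclopentane closes in the 5-exo-trig mode. C3a is set in the intermolecular addition, which should occur anti to the alkenyl arm, the larger substituent on the neighbouring quaternary C7a, so that the new chain and the arm are trans-diequatorial and the ring fusion becomes trans. C1 is set in the ring closure through a chair-like transition state with the acetal-bearing alkene carbon pseudo-equatorial, which places the side arm cis to the angular methyl as in 17β-substituted steroid D rings. The step needs bimolecular trapping and ring closure to outrun 3-exo closure with 1,2-alkenyl shift and premature hydrogen transfer, which the excess of 14, the polarity alternation, the slow hydrogen donor and the E geometry (acetal C–H out of reach of a 1,5-hydrogen shift) should secure.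

**Step 9**
Reactants: 15 the hydrindane sulfone
Product: 17 2-Hy-acetaldehyde, via dimethyl acetal 16 (not isolated)
Conditions: 6% Na(Hg), Na2HPO4, MeOH–THF, −20 to 0 °C; then 1 M HCl, THF, 25 °C
Reagents that add atoms: water, O
Why: Reductive desulfonylation by electron transfer from sodium amalgam removes the activating group of the ethylene equivalent, and aqueous acid then hydrolyses the acetal to the aldehyde.

**Step 10**
Reactants: 17 2-Hy-acetaldehyde; 18 (tert-butyldimethylsilyloxy)acetaldehyde
Product: 21 (2E)-4-(tert-butyldimethylsilyloxy)-2-Hy-but-2-enal, via cyclohexylimine 19 (not isolated), via hydroxy imine 20 (not isolated)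
Conditions: c-C6H11NH2, 4 Å MS, Et2O, 25 °C; LiN(i-Pr)2, THF, −78 to 0 °C; 18, −78 °C; aq. (CO2H)2, 25 °C
Reagents that add atoms: water, O
Why: Directed aldol condensation: the lithiated cyclohexylimine of 17 adds to aldehyde 18 and acidic hydrolysis with dehydration gives the 2-substituted enal, for which the E isomer (CH2OSi cis to the ring, trans to CHO) is the thermodynamic one.

**Step 11**
Reactants: 21 the (E)-enal
Product: 22 (2E)-4-(tert-butyldimethylsilyloxy)-2-Hy-but-2-en-1-ol
Conditions: NaBH4, CeCl3·7H2O, MeOH, −20 °C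
Reagents that add atoms: none
Why: Luche reduction gives selective 1,2-reduction of the enal to the allylic alcohol without touching the alkene geometry.

**Step 12**
Reactants: 23 (R)-malic acid
Product: 25 (3R)-3-hydroxy-4-methoxy-4-oxobutanoic acid, via trifluoroacetoxy anhydride 24 (not isolated)
Conditions: (CF3CO)2O, 0 to 25 °C; evaporate; MeOH, 25 °C
Reagents that add atoms: methanol, CO
Why: Trifluoroacetic anhydride gives the O-trifluoroacetyl cyclic anhydride, which methanol opens at the more electrophilic carbonyl next to the acyloxy group and then deacylates, leaving the distal carboxylic acid free (regioselective anhydride alcoholysis).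

**Step 13**
Reactants: 22 the allylic alcohol; 25 the malic acid 1-methyl ester
Product: 26 1-methyl 4-[(2E)-4-(tert-butyldimethylsilyloxy)-2-Hy-but-2-en-1-yl] (2R)-2-hydroxybutanedioate
Conditions: EDC·HCl, DMAP (cat.), CH2Cl2, 0 to 25 °C
Reagents that add atoms: none
Why: Steglich-type carbodiimide esterification; the primary allylic alcohol should outcompete the hindered, electron-poor secondary hydroxyl of 25.

**Step 14**
Reactants: 26 the malate allyl ester
Product: 28 (2S,3R)-2-[(2R)-1-(tert-butyldimethylsilyloxy)-3-Hy-but-3-en-2-yl]-3-hydroxy-4-methoxy-4-oxobutanoic acid, via dilithium enolate 27 (not isolated)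
Conditions: LiN(i-Pr)2 (3 equiv), THF, −78 to 25 °C; aq. HCl work-up
Reagents that add atoms: none
Why: Dianionic Ireland–Claisen rearrangement: the lithium alkoxide and ester enolate form a six-membered chelate (enolate oxygen cis to the carbinol carbon) that reacts on the face anti to the CO2Me group, as in the Fráter–Seebach alkylation, and the chair transition state with the CH2OSi group of the E-alkene equatorial sets the side-chain CH centre while the [3,3] shift creates the 1,1-disubstituted alkene.

**Step 15**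
Reactants: 28 the Claisen acid
Product: 31 (3R,4R)-4-[(2R)-1-(tert-butyldimethylsilyloxy)-3-Hy-but-3-en-2-yl]-3-hydroxyoxolan-2-one, via mixed anhydride 29 (not isolated), via hydroxy ester 30 (not isolated)
Conditions: i-BuOCOCl, N-methylmorpholine, THF, −15 °C; NaBH4, H2O, 0 °C; PPTS (cat.), CH2Cl2, 25 °C
Reagents that add atoms: none
Why: The free acid is activated selectively as a mixed carbonic anhydride and reduced by NaBH4 to the primary alcohol, which closes the γ-lactone on the neighbouring methyl ester under mild acid (five-membered ring favoured).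

**Step 16**
Reactants: 31 the silyl ether lactone
Product: 32 (3R,4R)-3-hydroxy-4-[(2R)-1-hydroxy-3-Hy-but-3-en-2-yl]oxolan-2-one
Conditions: HF·pyridine, THF, 0 to 25 °C
Reagents that add atoms: none
Why: Fluoride-mediated cleavage of the primary silyl ether under slightly acidic conditions, which should not epimerise the α-hydroxy lactone.

**Step 17**
Reactants: 32 the diol lactone
Product: 33 (2R)-2-[(3R,4R)-4-hydroxy-5-oxooxolan-3-yl]-3-[(1R,3aS,7aS)-4,4,7a-trimethyloctahydro-1H-inden-1-yl]but-3-en-1-yl acetate (target)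
Conditions: AcCl, 2,4,6-collidine, CH2Cl2, −78 °C
Reagents that add atoms: acetyl chloride, CC(Cl)=O
Why: Kinetic acylation at low temperature with a hindered pyridine base selects the primary alcohol over the hindered, less nucleophilic α-hydroxy lactone hydroxyl.

**Compound list**

1 | 2,2,6-trimethylcyclohexan-1-one | CC1CCCC(C)(C)C1=O | starting material
2 | allyl chloroformate | C=CCOC(Cl)=O | starting material
3 | lithium 2,6,6-trimethylcyclohex-1-en-1-olate | [Li+].[O-]C1=C(C)CCCC1(C)C | intermediate
4 | allyl 2,6,6-trimethylcyclohex-1-en-1-yl carbonate | C=CCOC(=O)OC1=C(C)CCCC1(C)C | intermediate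
5 | (2R)-2-allyl-2,6,6-trimethylcyclohexan-1-one | C=CC[C@@]1(C)CCCC(C)(C)C1=O | intermediate
6 | B-alkyl-9-borabicyclo[3.3.1]nonane adduct of 5 (boron on the terminal carbon, quaternary centre unchanged) | B1(CCC[C@@]2(C)CCCC(C)(C)C2=O)C2CCCC1CCC2 | intermediate
7 | (2R)-2-(3-hydroxypropyl)-2,6,6-trimethylcyclohexan-1-one | OCCC[C@@]1(C)CCCC(C)(C)C1=O | intermediate
8 | 3-[(1R)-1,3,3-trimethyl-2-oxocyclohexyl]propanal | O=CCC[C@@]1(C)CCCC(C)(C)C1=O | intermediate
9 | (2E)-3-[(1R)-1,3,3-trimethyl-2-oxocyclohexyl]prop-2-enal | O=C/C=C/[C@@]1(C)CCCC(C)(C)C1=O | intermediate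
10 | (2R)-2-[(1E)-3,3-dimethoxyprop-1-en-1-yl]-2,6,6-trimethylcyclohexan-1-one | COC(OC)/C=C/[C@@]1(C)CCCC(C)(C)C1=O | intermediate
11 | (2R)-2-[(1E)-3,3-dimethoxyprop-1-en-1-yl]-2,6,6-trimethylcyclohexan-1-ol, both C1 epimers | COC(OC)/C=C/[C@@]1(C)CCCC(C)(C)C1O | intermediate
12 | sodium O-alkyl carbonodithioate of 11, both C1 epimers | [Na+].COC(OC)/C=C/[C@@]1(C)CCCC(C)(C)C1OC(=S)[S-] | intermediate
13 | O-{(2R)-2-[(1E)-3,3-dimethoxyprop-1-en-1-yl]-2,6,6-trimethylcyclohexyl} S-methyl carbonodithioate, both C1 epimers | COC(OC)/C=C/[C@@]1(C)CCCC(C)(C)C1OC(=S)SC | intermediate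
14 | phenyl vinyl sulfone | C=CS(=O)(=O)c1ccccc1 | starting material
15 | 1-(2,2-dimethoxyethyl)-4,4,7a-trimethyl-2-(phenylsulfonyl)octahydro-1H-indene, trans-fused, C1 arm cis to 7a-methyl, both C2 epimers | COC(OC)C[C@H]1C(S(=O)(=O)c3ccccc3)C[C@H]2C(C)(C)CCC[C@]12C | intermediate
16 | 1-(2,2-dimethoxyethyl)-4,4,7a-trimethyloctahydro-1H-indene (Hy–CH2CH(OMe)2) | COC(OC)C[C@H]1CC[C@H]2C(C)(C)CCC[C@]12C | intermediate
17 | 2-Hy-acetaldehyde | O=CC[C@H]1CC[C@H]2C(C)(C)CCC[C@]12C | intermediate
18 | (tert-butyldimethylsilyloxy)acetaldehyde | CC(C)(C)[Si](C)(C)OCC=O | starting material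
19 | N-cyclohexyl imine of 17 | C1CCCCC1N=CC[C@H]2CC[C@H]3C(C)(C)CCC[C@]23C | intermediate
20 | N-cyclohexyl imine of 4-(tert-butyldimethylsilyloxy)-3-hydroxy-2-Hy-butanal, mixture at the two new centres | C1CCCCC1N=CC(C(O)CO[Si](C)(C)C(C)(C)C)[C@H]2CC[C@H]3C(C)(C)CCC[C@]23C | intermediate
21 | (2E)-4-(tert-butyldimethylsilyloxy)-2-Hy-but-2-enal | O=C/C(=C/CO[Si](C)(C)C(C)(C)C)[C@H]1CC[C@H]2C(C)(C)CCC[C@]12C | intermediate
22 | (2E)-4-(tert-butyldimethylsilyloxy)-2-Hy-but-2-en-1-ol | OC/C(=C/CO[Si](C)(C)C(C)(C)C)[C@H]1CC[C@H]2C(C)(C)CCC[C@]12C | intermediate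
23 | (R)-malic acid | OC(=O)[C@H](O)CC(=O)O | starting material
24 | (3R)-2,5-dioxooxolan-3-yl trifluoroacetate | O=C1OC(=O)C[C@H]1OC(=O)C(F)(F)F | intermediate
25 | (3R)-3-hydroxy-4-methoxy-4-oxobutanoic acid | COC(=O)[C@H](O)CC(=O)O | intermediate
26 | 1-methyl 4-[(2E)-4-(tert-butyldimethylsilyloxy)-2-Hy-but-2-en-1-yl] (2R)-2-hydroxybutanedioate | COC(=O)[C@H](O)CC(=O)OC/C(=C/CO[Si](C)(C)C(C)(C)C)[C@H]1CC[C@H]2C(C)(C)CCC[C@]12C | intermediate
27 | dilithium alkoxide–ester enolate of 26 (enolate oxygen cis to the carbinol carbon) | [Li+].[Li+].COC(=O)[C@H]([O-])/C=C(\[O-])OC/C(=C/CO[Si](C)(C)C(C)(C)C)[C@H]1CC[C@H]2C(C)(C)CCC[C@]12C | intermediate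
28 | (2S,3R)-2-[(2R)-1-(tert-butyldimethylsilyloxy)-3-Hy-but-3-en-2-yl]-3-hydroxy-4-methoxy-4-oxobutanoic acid | C=C([C@H]1CC[C@H]2C(C)(C)CCC[C@]12C)[C@H](CO[Si](C)(C)C(C)(C)C)[C@H](C(=O)O)[C@@H](O)C(=O)OC | intermediate
29 | isobutyl carbonic mixed anhydride of 28 | C=C([C@H]1CC[C@H]2C(C)(C)CCC[C@]12C)[C@H](CO[Si](C)(C)C(C)(C)C)[C@H](C(=O)OC(=O)OCC(C)C)[C@@H](O)C(=O)OC | intermediate
30 | methyl (2R,3R)-2-hydroxy-3-(hydroxymethyl)-4-silyloxymethyl-5-Hy-hex-5-enoate type hydroxy ester (acid of 28 reduced to CH2OH) | C=C([C@H]1CC[C@H]2C(C)(C)CCC[C@]12C)[C@H](CO[Si](C)(C)C(C)(C)C)[C@H](CO)[C@@H](O)C(=O)OC | intermediate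
31 | (3R,4R)-4-[(2R)-1-(tert-butyldimethylsilyloxy)-3-Hy-but-3-en-2-yl]-3-hydroxyoxolan-2-one | C=C([C@H]1CC[C@H]2C(C)(C)CCC[C@]12C)[C@H](CO[Si](C)(C)C(C)(C)C)[C@@H]1COC(=O)[C@@H]1O | intermediate
32 | (3R,4R)-3-hydroxy-4-[(2R)-1-hydroxy-3-Hy-but-3-en-2-yl]oxolan-2-one | C=C([C@H]1CC[C@H]2C(C)(C)CCC[C@]12C)[C@H](CO)[C@@H]1COC(=O)[C@@H]1O | intermediate
33 | (2R)-2-[(3R,4R)-4-hydroxy-5-oxooxolan-3-yl]-3-[(1R,3aS,7aS)-4,4,7a-trimethyloctahydro-1H-inden-1-yl]but-3-en-1-yl acetate | C=C([C@H]1CC[C@H]2C(C)(C)CCC[C@]12C)[C@H](COC(C)=O)[C@@H]1COC(=O)[C@@H]1O | target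

**Count**

Total steps: 17. Longest linear sequence: 16 (steps 1–11 and 13–17; step 12 prepares the malate half-ester).

**Steps most likely to fail**

1. Step 8. The intermolecular radical addition may occur on the wrong face (cis ring fusion) or the ring closure may give the C1 epimer. Hydrogen transfer may also intercept the sulfonyl radical before it cyclises, or the first radical may undergo a 1,2-alkenyl shift.

2. Step 14. Enolisation of the hindered ester may be incomplete, the dianion may condense or eliminate on warming, or facial selectivity of the chelate may be eroded by the bulky 2-substituent. Fallback (from 22, back at 31): stereocontrol would come from a chiral boron reagent, and the hydroxyl would be added afterwards. Esterification of 22 with 4-tert-butoxy-4-oxobutanoic acid (EDC, DMAP) would give the mixed succinate F1. Ireland–Claisen rearrangement of its boron enolate would give acid F2; the enolate would be made with the chiral B-bromo-4,5-diphenyl-1,3-bis(p-tolylsulfonyl)-1,3,2-diazaborolidine and the tertiary amine that places the boron–oxygen cis to the α-substituent. Reduction through the mixed anhydride F3 (i-BuOCOCl, N-methylmorpholine; NaBH4) to the hydroxy ester F4 and acid-catalysed lactonisation would give the deoxy lactone F5. Enolate hydroxylation (LiN(SiMe3)2; 2-(phenylsulfonyl)-3-phenyloxaziridine) anti to the ring substituent would give the trans hydroxy lactone F6. Mitsunobu inversion with 4-nitrobenzoic acid would give the cis 4-nitrobenzoate F7, and mild methanolysis (K2CO3, MeOH, 0 °C) would return to 31.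

3. Step 10. Aldehyde 18 may self-condense, the silyl ether may be lost during the acidic dehydration, or the alkene may form as an E/Z mixture. Fallback (from 17, back at 22): the condensation would be moved to the ester level. Pinnick oxidation (NaClO2, NaH2PO4, 2-methylbut-2-ene) would give Hy-acetic acid F8, and Me3SiCHN2 its methyl ester F9. The ester enolate (LiN(i-Pr)2) would add to 18 to give the aldol F10. Mesylation to F11 and E1cB elimination with DBU, which is under thermodynamic control and gives separable isomers, would give the (E)-enoate F12. Reduction with i-Bu2AlH would return to 22.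

**Further compounds**

F1 | step 14 | tert-butyl (2E)-4-(tert-butyldimethylsilyloxy)-2-Hy-but-2-en-1-yl butanedioate | CC(C)(C)OC(=O)CCC(=O)OC/C(=C/CO[Si](C)(C)C(C)(C)C)[C@H]1CC[C@H]2C(C)(C)CCC[C@]12C
F2 | step 14 | 4-tert-butoxy-2-[(2R)-1-(tert-butyldimethylsilyloxy)-3-Hy-but-3-en-2-yl]-4-oxobutanoic acid, configured as in 28 | C=C([C@H]1CC[C@H]2C(C)(C)CCC[C@]12C)[C@H](CO[Si](C)(C)C(C)(C)C)[C@H](C(=O)O)CC(=O)OC(C)(C)C
F3 | step 14 | isobutyl carbonic mixed anhydride of F2 | C=C([C@H]1CC[C@H]2C(C)(C)CCC[C@]12C)[C@H](CO[Si](C)(C)C(C)(C)C)[C@H](C(=O)OC(=O)OCC(C)C)CC(=O)OC(C)(C)C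
F4 | step 14 | tert-butyl hydroxy ester from reduction of F2 | C=C([C@H]1CC[C@H]2C(C)(C)CCC[C@]12C)[C@H](CO[Si](C)(C)C(C)(C)C)[C@H](CO)CC(=O)OC(C)(C)C
F5 | step 14 | 4-[(2R)-1-(tert-butyldimethylsilyloxy)-3-Hy-but-3-en-2-yl]oxolan-2-one, ring carbon configured as in 31 | C=C([C@H]1CC[C@H]2C(C)(C)CCC[C@]12C)[C@H](CO[Si](C)(C)C(C)(C)C)[C@@H]1COC(=O)C1
F6 | step 14 | trans 3-hydroxy epimer of 31 | C=C([C@H]1CC[C@H]2C(C)(C)CCC[C@]12C)[C@H](CO[Si](C)(C)C(C)(C)C)[C@@H]1COC(=O)[C@H]1O
F7 | step 14 | 4-nitrobenzoate of 31 (cis) | C=C([C@H]1CC[C@H]2C(C)(C)CCC[C@]12C)[C@H](CO[Si](C)(C)C(C)(C)C)[C@@H]1COC(=O)[C@@H]1OC(=O)c3ccc(cc3)[N+](=O)[O-]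
F8 | step 10 | 2-Hy-acetic acid | OC(=O)C[C@H]1CC[C@H]2C(C)(C)CCC[C@]12C
F9 | step 10 | methyl 2-Hy-acetate | COC(=O)C[C@H]1CC[C@H]2C(C)(C)CCC[C@]12C
F10 | step 10 | methyl 4-(tert-butyldimethylsilyloxy)-3-hydroxy-2-Hy-butanoate, mixture at the two new centres | COC(=O)C(C(O)CO[Si](C)(C)C(C)(C)C)[C@H]1CC[C@H]2C(C)(C)CCC[C@]12C
F11 | step 10 | methanesulfonate of F10 | COC(=O)C(C(OS(C)(=O)=O)CO[Si](C)(C)C(C)(C)C)[C@H]1CC[C@H]2C(C)(C)CCC[C@]12C
F12 | step 10 | methyl (2E)-4-(tert-butyldimethylsilyloxy)-2-Hy-but-2-enoate | COC(=O)/C(=C/CO[Si](C)(C)C(C)(C)C)[C@H]1CC[C@H]2C(C)(C)CCC[C@]12C
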